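**Retrosynthetic overview**
1. C6–O ester bond: Mitsunobu union, with inversion at C6, of the macrocyclic 6-epi alcohol and (2S,3S)-epoxyangelic acid; the acid comes from ethyl (S)-3-hydroxybutanoate.
2. C6–C7 bond: blue-light photoredox/chromium allylation of a Z-enal by a tethered 3-(bromomethyl)butenolide. It closes the ten-membered carbocycle, unmasks the α-methylene lactone and sets C7 and C6.
3. Butenolide (C7=C11): acylation of the C8 allylic alcohol by 2-(bromomethyl)acrylic acid, then ring-closing metathesis.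
4. Furanone (C1–C2, C3–O): acetylide of a bought Z-enynol adds to a γ-lactone carbonyl; amine-mediated cyclisation onto the ynone.
5. Ring order: bought γ-lactone (C8; C10 set on it by enolate alkylation) → furanone → butenolide → carbocycle plus α-methylene lactone → ester.

Assumption: all four starting materials are catalogue compounds, and the sesquiterpene carbons carry germacrane locants (C1 ketone, C3–O–C10 furanone bridge, C4=C5, C6 ester carbon, C8 lactone carbon, C11=C13, C12 lactone carbonyl).

**Route**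

Step 1
Reactants: 1 (S)-5-(hydroxymethyl)dihydrofuran-2(3H)-one
Product: 3 (S)-5-vinyldihydrofuran-2(3H)-one, via lactone aldehyde 2 (not isolated)
Conditions: (COCl)2, DMSO, Et3N, CH2Cl2, −78 °C; filter, concentrate; Ph3PCH3Br, KN(SiMe3)2, THF, −78 → 0 °C
Reagents that add atoms: methylenetriphenylphosphorane (from Ph3PCH3Br), C=P(c1ccccc1)(c1ccccc1)c1ccccc1
Why: Swern oxidation gives the fragile α-oxy aldehyde, which is methylenated at once by a Wittig reaction at low temperature, so the bought C8 centre (S, from L-glutamic acid) is carried through unchanged.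

Step 2
Reactants: 3 (S)-5-vinyldihydrofuran-2(3H)-one
Product: 4 (3R,5S)-3-hydroxy-5-vinyldihydrofuran-2(3H)-one
Conditions: LiN(iPr)2, THF, −78 °C; MoO(O2)2·pyridine·HMPA, −78 → −40 °C
Reagents that add atoms: MoO(O2)2·pyridine·HMPA (MoOPH), O=[Mo]12(OO1)OO2.c1ccncc1.CN(C)P(=O)(N(C)C)N(C)C
Why: Vedejs hydroxylation of the lactone enolate brings in the future C10 oxygen, mainly trans to the vinyl group; this centre is erased and reset in step 3, so its ratio does not matter.

Step 3
Reactants: 4 (3R,5S)-3-hydroxy-5-vinyldihydrofuran-2(3H)-one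
Product: 5 (3S,5S)-3-hydroxy-3-methyl-5-vinyldihydrofuran-2(3H)-one
Conditions: LiN(iPr)2 (2.3 equiv), THF/DMPU, −78 → −45 °C; MeI, −78 °C
Reagents that add atoms: iodomethane, CI
Why: C-alkylation of the planar alkoxide–enolate dianion; methyl iodide enters anti to the C5 vinyl group (1,3-induction in γ-substituted butyrolactone enolates), so CH3 is trans and OH cis to vinyl, which is (S) at the future C10.

Step 4
Reactants: 6 (Z)-3-methylpent-2-en-4-yn-1-ol
Product: 7 (Z)-triethyl[(3-methylpent-2-en-4-yn-1-yl)oxy]silane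
Conditions: Et3SiCl, imidazole, CH2Cl2, 0 °C
Reagents that add atoms: chlorotriethylsilane, CC[Si](Cl)(CC)CC
Why: Silylation masks the primary hydroxyl, which would otherwise add 5-exo to the ynone of step 5 and give a furan; the Z-alkene (future C4=C5) is bought.

Step 5
Reactants: 5 (3S,5S)-3-hydroxy-3-methyl-5-vinyldihydrofuran-2(3H)-one; 7 (Z)-triethyl[(3-methylpent-2-en-4-yn-1-yl)oxy]silane
Product: 10 (S)-5-[(Z)-4-hydroxybut-2-en-2-yl]-2-[(S)-2-hydroxybut-3-en-1-yl]-2-methylfuran-3(2H)-one, via ynone 8 (not isolated), via enaminone 9 (not isolated)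
Conditions: 7, n-BuLi, THF, −78 °C; 5 + LiN(SiMe3)2, −78 → −40 °C; AcOH; Et2NH, EtOH, 20 °C; 1 M HCl, 0 °C
Reagents that add atoms: none
Why: Acetylide addition to the lactone carbonyl stops at the lithium lactolate and gives the α′-hydroxy ynone; diethylamine conjugate addition followed by acid lets only the tertiary C10 hydroxyl close a five-membered ring at the iminium carbon (3(2H)-furanone synthesis by addition–elimination), the acid also removes the silyl group, and no stereocentre is touched.

Step 6
Reactants: 10 (S)-5-[(Z)-4-hydroxybut-2-en-2-yl]-2-[(S)-2-hydroxybut-3-en-1-yl]-2-methylfuran-3(2H)-one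
Product: 11 (Z)-3-{(S)-5-[(S)-2-hydroxybut-3-en-1-yl]-5-methyl-4-oxo-4,5-dihydrofuran-2-yl}but-2-enal
Conditions: TEMPO (10 mol %), PhI(OAc)2 (1.05 equiv), CH2Cl2, 20 °C
Reagents that add atoms: none
Why: Oxoammonium (TEMPO) oxidation is selective for the primary allylic alcohol over the secondary C8 alcohol and is mild enough to keep the Z-enal geometry.

Step 7
Reactants: 11 (Z)-3-{(S)-5-[(S)-2-hydroxybut-3-en-1-yl]-5-methyl-4-oxo-4,5-dihydrofuran-2-yl}but-2-enal; 12 2-(bromomethyl)acrylic acid
Product: 13 (S)-1-{(S)-2-methyl-3-oxo-5-[(Z)-4-oxobut-2-en-2-yl]-2,3-dihydrofuran-2-yl}but-3-en-2-yl 2-(bromomethyl)acrylate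
Conditions: DIC, DMAP (10 mol %), CH2Cl2, −20 → 0 °C
Reagents that add atoms: none
Why: Steglich esterification of the only remaining hydroxyl (C8) at low temperature, with retention at C8.

Step 8
Reactants: 13 (S)-1-{(S)-2-methyl-3-oxo-5-[(Z)-4-oxobut-2-en-2-yl]-2,3-dihydrofuran-2-yl}but-3-en-2-yl 2-(bromomethyl)acrylate
Product: 14 (Z)-3-{(S)-5-{[(S)-4-(bromomethyl)-5-oxo-2,5-dihydrofuran-2-yl]methyl}-5-methyl-4-oxo-4,5-dihydrofuran-2-yl}but-2-enal
Conditions: second-generation Hoveyda–Grubbs catalyst RuCl2(H2IMes)(=CH-C6H4-2-OiPr) (10 mol %), toluene, 80 °C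
Reagents that add atoms: none
Why: Ring-closing metathesis of the vinyl group with the 1,1-disubstituted acrylate gives the five-membered butenolide; the trisubstituted enal alkene and the furanone alkene are inert, and the conditions are base-free so the butenolide γ-centre (C8) does not epimerise.

Step 9
Reactants: 14 (Z)-3-{(S)-5-{[(S)-4-(bromomethyl)-5-oxo-2,5-dihydrofuran-2-yl]methyl}-5-methyl-4-oxo-4,5-dihydrofuran-2-yl}but-2-enal
Product: 15 (4Z,6R,7S,8S,10S)-6-hydroxy-1-oxo-3,10-epoxygermacra-2,4,11(13)-trien-12,8-olide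
Conditions: CrCl3·3THF (20 mol %), 4CzIPN (2 mol %), Hantzsch ester (1.5 equiv), NaHCO3 (3 equiv), degassed DMF (2 mM), 450 nm LEDs, 20 °C
Reagents that add atoms: none
Why: Proposed new method: an intramolecular photoredox/chromium-catalysed Barbier allylation that uses a 3-(bromomethyl)butenolide as pronucleophile to close a ten-membered ring. Excited 4CzIPN (2,4,5,6-tetrakis(carbazol-9-yl)isophthalonitrile) is reductively quenched by the Hantzsch ester, and the reduced dye turns trivalent chromium into divalent chromium. Two divalent chromium centres convert the allylic bromide, via the allyl radical, into a σ-allyl trivalent chromium species. This adds at its γ-carbon (C7) to the chromium-bound enal carbonyl (C6) through a closed six-membered chair transition state, and the double bond moves out to C11=C13. Attack on the butenolide face anti to the C8–C9 bond gives the 7,8-trans lactone. The ring-enforced E-type allyl geometry gives the anti adduct, which is the 6R alcohol. Protonation by the Hantzsch pyridinium frees 15 and trivalent chromium. The substrate does not absorb at 450 nm, and sensitised Z/E scrambling of the acyclic enal is harmless because only the Z isomer can reach C7. Closest known reaction types: stoichiometric Zn, In or CrCl2 Barbier additions of 3-(bromomethyl)butenolides to aldehydes, Nozaki–Hiyama–Kishi-type macrocyclisations, and intermolecular photoredox chromium-catalysed aldehyde allylations.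

Step 10
Reactants: 16 ethyl (S)-3-hydroxybutanoate
Product: 17 ethyl (2S,3S)-3-hydroxy-2-methylbutanoate
Conditions: LiN(iPr)2 (2.2 equiv), THF, −78 → −20 °C; MeI, DMPU, −78 → 0 °C
Reagents that add atoms: iodomethane, CI
Why: Fráter–Seebach alkylation; the chelated alkoxide–enolate is methylated anti to the C3 methyl, giving the anti (2S,3S) product from the bought (S) carbinol.

Step 11
Reactants: 17 ethyl (2S,3S)-3-hydroxy-2-methylbutanoate
Product: 18 ethyl (2S,3S)-2,3-dihydroxy-2-methylbutanoate
Conditions: LiN(iPr)2 (2.3 equiv), THF, −78 → −20 °C; MoO(O2)2·pyridine·HMPA, −78 → −40 °C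
Reagents that add atoms: MoO(O2)2·pyridine·HMPA (MoOPH), O=[Mo]12(OO1)OO2.c1ccncc1.CN(C)P(=O)(N(C)C)N(C)C
Why: A second Fráter–Seebach-type trapping, here Vedejs hydroxylation; the oxygen electrophile takes the same anti face of the chelated dianion, so the quaternary centre forms with OH anti and CH3 syn to the C3 hydroxyl (2S).

Step 12
Reactants: 18 ethyl (2S,3S)-2,3-dihydroxy-2-methylbutanoate
Product: 21 (2S,3S)-2,3-dimethyloxirane-2-carboxylic acid, via cyclic orthoacetate 19 (not isolated), via bromo acetate 20 (not isolated)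
Conditions: MeC(OMe)3, PPTS (cat.), CH2Cl2; AcBr, CH2Cl2, 0 °C; KOH, MeOH/H2O, 0 → 20 °C; cold 1 M HCl to pH 3
Reagents that add atoms: none
Why: Kolb–Sharpless diol-to-epoxide conversion; bromide opens the acetoxonium ion at the secondary carbon with inversion and the freed tertiary alkoxide closes with a second inversion, so both centres are retained and the cis (angelate-type) epoxide results, the base then saponifying the ester.

Step 13
Reactants: 15 (4Z,6R,7S,8S,10S)-6-hydroxy-1-oxo-3,10-epoxygermacra-2,4,11(13)-trien-12,8-olide; 21 (2S,3S)-2,3-dimethyloxirane-2-carboxylic acid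
Product: 22 (4Z,6S,7R,8S,10S)-6-[(2S,3S)-2,3-dimethyloxirane-2-carbonyloxy]-1-oxo-3,10-epoxygermacra-2,4,11(13)-trien-12,8-olide
Conditions: PPh3, DIAD (premixed), toluene, 0 → 20 °C
Reagents that add atoms: none
Why: Mitsunobu esterification; the carboxylate displaces the oxyphosphonium group at C6 by SN2 with clean inversion (6R → 6S), under neutral conditions that spare the epoxide and the α-methylene lactone.

**Compound list**
1 | (S)-5-(hydroxymethyl)dihydrofuran-2(3H)-one | O=C1CC[C@@H](CO)O1 | starting material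
2 | (S)-5-oxotetrahydrofuran-2-carbaldehyde | O=C[C@@H]1CCC(=O)O1 | intermediate (not isolated)
3 | (S)-5-vinyldihydrofuran-2(3H)-one | C=C[C@@H]1CCC(=O)O1 | intermediate
4 | (3R,5S)-3-hydroxy-5-vinyldihydrofuran-2(3H)-one (major epimer) | C=C[C@@H]1C[C@@H](O)C(=O)O1 | intermediate
5 | (3S,5S)-3-hydroxy-3-methyl-5-vinyldihydrofuran-2(3H)-one | C=C[C@@H]1C[C@](C)(O)C(=O)O1 | intermediate
6 | (Z)-3-methylpent-2-en-4-yn-1-ol | C#C/C(C)=C\CO | starting material
7 | (Z)-triethyl[(3-methylpent-2-en-4-yn-1-yl)oxy]silane | C#C/C(C)=C\CO[Si](CC)(CC)CC | intermediate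
8 | (2Z,7S,9S)-7,9-dihydroxy-3,7-dimethyl-1-(triethylsilyloxy)undeca-2,10-dien-4-yn-6-one | CC[Si](CC)(CC)OC/C=C(C)\C#CC(=O)[C@@](C)(O)C[C@H](O)C=C | intermediate (not isolated)
9 | (2Z,4E,7S,9S)-4-(diethylamino)-7,9-dihydroxy-3,7-dimethyl-1-(triethylsilyloxy)undeca-2,4,10-trien-6-one | CC[Si](CC)(CC)OC/C=C(C)\C(=C/C(=O)[C@@](C)(O)C[C@H](O)C=C)N(CC)CC | intermediate (not isolated)
10 | (S)-5-[(Z)-4-hydroxybut-2-en-2-yl]-2-[(S)-2-hydroxybut-3-en-1-yl]-2-methylfuran-3(2H)-one | C=C[C@@H](O)C[C@]1(C)OC(=CC1=O)/C(C)=C\CO | intermediate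
11 | (Z)-3-{(S)-5-[(S)-2-hydroxybut-3-en-1-yl]-5-methyl-4-oxo-4,5-dihydrofuran-2-yl}but-2-enal | C=C[C@@H](O)C[C@]1(C)OC(=CC1=O)/C(C)=C\C=O | intermediate
12 | 2-(bromomethyl)acrylic acid | OC(=O)C(=C)CBr | starting material
13 | (S)-1-{(S)-2-methyl-3-oxo-5-[(Z)-4-oxobut-2-en-2-yl]-2,3-dihydrofuran-2-yl}but-3-en-2-yl 2-(bromomethyl)acrylate | C=C[C@@H](OC(=O)C(=C)CBr)C[C@]1(C)OC(=CC1=O)/C(C)=C\C=O | intermediate
14 | (Z)-3-{(S)-5-{[(S)-4-(bromomethyl)-5-oxo-2,5-dihydrofuran-2-yl]methyl}-5-methyl-4-oxo-4,5-dihydrofuran-2-yl}but-2-enal | BrCC1=C[C@H](C[C@]2(C)OC(=CC2=O)/C(C)=C\C=O)OC1=O | intermediate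
15 | (4Z,6R,7S,8S,10S)-6-hydroxy-1-oxo-3,10-epoxygermacra-2,4,11(13)-trien-12,8-olide (6-epimer of the deacylated target) | C=C1C(=O)O[C@H]2C[C@]3(C)OC(=CC3=O)/C(C)=C\[C@@H](O)[C@H]12 | intermediate
16 | ethyl (S)-3-hydroxybutanoate | CCOC(=O)C[C@H](C)O | starting material
17 | ethyl (2S,3S)-3-hydroxy-2-methylbutanoate | CCOC(=O)[C@@H](C)[C@H](C)O | intermediate
18 | ethyl (2S,3S)-2,3-dihydroxy-2-methylbutanoate | CCOC(=O)[C@@](C)(O)[C@H](C)O | intermediate
19 | ethyl (4S,5S)-2-methoxy-2,4,5-trimethyl-1,3-dioxolane-4-carboxylate (both epimers at the orthoester carbon) | CCOC(=O)[C@@]1(C)OC(C)(OC)O[C@H]1C | intermediate (not isolated)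
20 | ethyl (2R,3R)-2-acetoxy-3-bromo-2-methylbutanoate | CCOC(=O)[C@@](C)(OC(C)=O)[C@@H](C)Br | intermediate (not isolated)
21 | (2S,3S)-2,3-dimethyloxirane-2-carboxylic acid (epoxyangelic acid) | OC(=O)[C@@]1(C)O[C@H]1C | intermediate
22 | (4Z,6S,7R,8S,10S)-6-[(2S,3S)-2,3-dimethyloxirane-2-carbonyloxy]-1-oxo-3,10-epoxygermacra-2,4,11(13)-trien-12,8-olide (CNP0258430.1) | C=C1C(=O)O[C@H]2C[C@]3(C)OC(=CC3=O)/C(C)=C\[C@H](OC(=O)[C@@]3(C)O[C@H]3C)[C@H]12 | target

**Step count**
Total: 13 steps. Longest linear sequence: 9 steps (1, 2, 3, 5, 6, 7, 8, 9, 13).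

**Steps most likely to fail**

Step 9 (the new ring closure). The medium ring is strained, the allylchromium species can be protonated instead of adding, and the C6/C7 outcome rests on a transition-state argument, not on precedent for this substrate. The fallback sets out from 14 and comes back at 15. It gives up the light-driven catalytic cycle and closes the same bond by classical stoichiometric metal insertion: activated Zn dust in THF/saturated aqueous NH4Cl at 2 mM, or stoichiometric CrCl2 in DMF. This is the known Barbier/Nozaki–Hiyama–Kishi chemistry of 3-(bromomethyl)butenolides with aldehydes. No new compound arises on this path, so its entry below is none F0.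

Step 3 (dianion methylation). The lactone alkoxide–enolate may O-methylate, fragment or alkylate with poor facial control. The fallback sets out from 4 and comes back at 5, replacing the dianion with a protected mono-enolate. Silylation (tBuMe2SiCl, imidazole, DMF) gives (3R,5S)-3-(tert-butyldimethylsilyloxy)-5-vinyldihydrofuran-2(3H)-one F1. Enolate methylation (LiN(iPr)2, MeI, THF/DMPU, −78 °C), again anti to the vinyl group, gives (3S,5S)-3-(tert-butyldimethylsilyloxy)-3-methyl-5-vinyldihydrofuran-2(3H)-one F2. Bu4NF/AcOH in THF then returns 5.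

Step 13 (Mitsunobu with a bulky α,α-disubstituted acid on a hindered allylic alcohol). Elimination, SN2′ attack or no reaction are possible. The fallback sets out from 15 and comes back at 22, forming the ester bond by acyl transfer instead of carboxylate alkylation. Mitsunobu inversion with the small, more acidic formic acid (PPh3, DIAD, THF) gives (4Z,6S,7R,8S,10S)-6-formyloxy-1-oxo-3,10-epoxygermacra-2,4,11(13)-trien-12,8-olide F3. Mild methanolysis (KHCO3, MeOH, 0 °C) gives (4Z,6S,7S,8S,10S)-6-hydroxy-1-oxo-3,10-epoxygermacra-2,4,11(13)-trien-12,8-olide F4. Yamaguchi esterification of this alcohol with 21 (2,4,6-trichlorobenzoyl chloride, Et3N, then DMAP, toluene, 0 °C) proceeds with retention and gives 22. The same 6S alcohol would also be the entry point if step 9 turned out syn-selective.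

**Further compounds**
F0 | step 9 | none | none
F1 | step 3 | (3R,5S)-3-(tert-butyldimethylsilyloxy)-5-vinyldihydrofuran-2(3H)-one | C=C[C@@H]1C[C@@H](O[Si](C)(C)C(C)(C)C)C(=O)O1
F2 | step 3 | (3S,5S)-3-(tert-butyldimethylsilyloxy)-3-methyl-5-vinyldihydrofuran-2(3H)-one | C=C[C@@H]1C[C@](C)(O[Si](C)(C)C(C)(C)C)C(=O)O1
F3 | step 13 | (4Z,6S,7R,8S,10S)-6-formyloxy-1-oxo-3,10-epoxygermacra-2,4,11(13)-trien-12,8-olide | C=C1C(=O)O[C@H]2C[C@]3(C)OC(=CC3=O)/C(C)=C\[C@H](OC=O)[C@H]12
F4 | step 13 | (4Z,6S,7S,8S,10S)-6-hydroxy-1-oxo-3,10-epoxygermacra-2,4,11(13)-trien-12,8-olide | C=C1C(=O)O[C@H]2C[C@]3(C)OC(=CC3=O)/C(C)=C\[C@H](O)[C@H]12
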